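- The 6 questions ask who leads after 8.0 min with 2.00 equiv of incoming ligand at 25 °C, 33 °C and 41 °C, and by how much; I want a bracket from counting first, rates second.

all flasks: starting complex 14 mM
- green: incoming ligand 1 equiv; temperature 29 °C; run made earlier
- ochre: incoming ligand 4 equiv; temperature 38 °C; run made earlier
- Wednesday's: incoming ligand 2.00 equiv; temperature 25 °C; time 8.0 min
- Thursday's: incoming ligand 2.00 equiv; temperature 33 °C; time 8.0 min
- Friday's: incoming ligand 2.00 equiv; temperature 41 °C; time 8.0 min

| run | time / min | starting complex / % | side product B / % | side product A / % | complex with one exchanged / % | complex with three exchanged / % |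
|---|---|---|---|---|---|---|
| green | 0.833 | 65.0 | 4.4 | 0.7 | 26.4 | 1.7 |
| green | 2.50 | 36.4 | 20.6 | 0 | 39.0 | 1.8 |
| green | 4.00 | 25.0 | 29.0 | 1.0 | 40.7 | 3.3 |
| green | 6.00 | 13.3 | 38.7 | 1.2 | 37.3 | 3.6 |
| green | 10.0 | 5.2 | 46.4 | 4.5 | 35.9 | 3.3 |
| ochre | 1.00 | 3.8 | 10.4 | 3.5 | 52.3 | 23.3 |
| ochre | 2.00 | 0 | 10.2 | 19.5 | 33.7 | 29.6 |
| ochre | 3.00 | 0 | 10.0 | 37.4 | 22.9 | 25.8 |
| ochre | 4.00 | 1.6 | 10.9 | 52.6 | 15.6 | 18.4 |
| ochre | 5.00 | 0 | 10.6 | 62.8 | 10.9 | 12.6 |

(each reading ± 1 percentage point)

1. which of these there is most of at the end, counted by the starting complex in it, Wednesday's (complex with three exchanged / complex with one exchanged / side product B / side product A)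
2. which of these there is most of at the end, counted by the starting complex in it, Thursday's (complex with three exchanged / complex with one exchanged / side product B / side product A)
3. which of these there is most of at the end, counted by the starting complex in it, Friday's (complex with three exchanged / complex with one exchanged / side product B / side product A)
4. amount of the one of these that there is most of at the end, in percent of the starting complex charged, Wednesday's
5. amount of the one of these that there is most of at the end, in percent of the starting complex charged, Thursday's
6. amount of the one of these that there is most of at the end, in percent of the starting complex charged, Friday's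

- percent here means starting complex units held: one side product B counts as two
- the numbers in the tables scatter by 1 percentage point (one standard deviation)
- steps thought possible: starting complex + complex with one exchanged -> side product B; complex with one exchanged + incoming ligand -> leaving ligand + complex with two exchanged; leaving ligand + complex with three exchanged -> side product A; starting complex + incoming ligand -> leaving ligand + complex with one exchanged; complex with two exchanged + incoming ligand -> leaving ligand + complex with three exchanged

- Side product B reads 46.4 % in the green run and 10.6 % in the ochre run; scaled by equivalents to 2.00 equiv, these give 23.2 % and 21.2 %, so I take their mean, 22.2 %.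
- From above I count ligand: a unit of charge holds one incoming ligand as complex with one exchanged, two as complex with two exchanged, 3 as complex with three exchanged or side product A, and 0.5 as side product B, which holds two units and one exchanged ligand.
- Subtracting the balance of the complex from that balance, once starting complex is used up, caps side product A plus complex with three exchanged at 55.5 %, the ligand ceiling: (equivalents − 1)/2 + B/4, in units of charge, reached with incoming ligand as limiting reagent and with no temperature in it.
- If complex with one exchanged leads instead, its lid is 77.8 %.
- From below, complex with three exchanged read at most 29.6 % in the ochre run, and at that reading the unread complex with two exchanged can hold the 7.00 % missing from the balance, so the larger of complex with one exchanged and side product A holds roughly 20.6 % or more.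
- To tighten, side product A passes complex with one exchanged by 3.00 min in the ochre run at 38 °C; with a second exchange proportional to [incoming ligand], 2.00 equiv moves that crossing out to about 6.00 min, so I commit to side product A on Friday's and complex with one exchanged on Wednesday's, with Thursday's open.
- The forecast says complex with one exchanged at 42 % on Wednesday's, complex with one exchanged at 35 % on Thursday's and side product A at 42 % on Friday's, holding that “the side-product B step competes only while starting complex remains”, and its amounts lie above 20.6 % and below 55.5 %.
- The flasks give complex with one exchanged at 44.5 % on Wednesday's, complex with one exchanged at 35.3 % on Thursday's and side product A at 40.1 % on Friday's, each above 20.6 % and below 55.5 %.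

    starting complex + complex with one exchanged → side product B (k = 0.247 M⁻¹ s⁻¹, Ea = 46.0 kJ mol⁻¹)
    complex with one exchanged + incoming ligand → leaving ligand + complex with two exchanged (k = 0.101 M⁻¹ s⁻¹, Ea = 58.0 kJ mol⁻¹)
    leaving ligand + complex with three exchanged → side product A (k = 0.189 M⁻¹ s⁻¹, Ea = 46.0 kJ mol⁻¹)
    starting complex + incoming ligand → leaving ligand + complex with one exchanged (k = 0.497 M⁻¹ s⁻¹, Ea = 51.0 kJ mol⁻¹)
    complex with two exchanged + incoming ligand → leaving ligand + complex with three exchanged (k = 0.899 M⁻¹ s⁻¹, Ea = 54.0 kJ mol⁻¹)
    (constants at 25 °C)

- In Friday's flask the first exchange and the B step ran while starting complex stood, and side product B read 22.6 % at 4.00 min and 23.1 % at 8.00 min; meanwhile the second exchange drew complex with one exchanged down to 28.1 %, with incoming ligand at 9.0 % of its charge. Friday's side product A plus complex with three exchanged stand at 44.9 %, and the ceiling minus the share for leftover ligand and complex with two exchanged gives 44.6 %. A flask like Friday's kept at 66 °C has 0.084 % of its incoming ligand left, its ceiling less complex with two exchanged is 53.8 %, and its side product A stands at 53.5 % after 8.00 min.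

The earlier runs and the new flask come from a simulation with constants of no real substance; the scatter is artificial.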